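Cuts: with ring B as the quinone ring (C1–C4, C4a, C8a), ring A as the benzo ring and the chain as C1'–C24', the retrosynthesis severs C1'–C2' (chloromethylquinone plus C29 alkenylalane), then C3–C1', then C8–C8a and C4a–C5 of ring A. In the chain it severs C3'–CH3, C4'–C5' and C12'–C13'.
Enabling feature: ring A (C4a, C5, C6, C7, C8, C8a) bears only the C8 methyl, which lies peri to C1=O, the ring B carbonyl whose other neighbour is methyl-bearing C2. C5–C8 and that methyl are therefore the five carbons of piperylene, and a bromine on the future C8a of a methylbenzoquinone fixes the orientation and later leaves as HBr.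
Forward order, core: ring B is bought as a cresol derivative and oxidized to the bromoquinone, ring A is closed on it by cycloaddition and aromatized, and C1' is added by chloromethylation.
Forward order, chain: farnesyl sulfone and a geraniol-derived C10 bromide give the C25 alcohol, three more carbons give the C28 alkyne, and methylalumination followed by nickel-catalysed coupling joins chain and quinone in the last step.
Stereochemistry: the target has no stereocentre. Of its five E olefins, C14'=C15' and C18'=C19' come from farnesol, C6'=C7' from geraniol, C10'=C11' from E-selective SeO2 oxidation and C2'=C3' from syn-carboalumination. The stereocentres of the cycloadduct and of the sulfone are transient.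

Key step: step 2

Assumption: farnesol, geraniol and piperylene are used as the isomerically pure E compounds. Any residual (Z)-piperylene hardly reaches the s-cis conformation and should stay inert in step 2.

Step 1
Reactants: 1 2,4-dibromo-6-methylphenol
Product: 2 2-bromo-6-methyl-1,4-benzoquinone
Conditions: CrO3, AcOH–H2O, 60 °C
Reagents that add atoms: chromium trioxide, O=[Cr](=O)=O; water, O
Why: Chromic acid oxidation of a 4-bromophenol takes up oxygen at the para carbon and expels its bromide (oxidative para-dehalogenation, a standard entry to 2,6-disubstituted 1,4-benzoquinones), while the ortho bromine stays in place.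

Step 2
Reactants: 2 2-bromo-6-methyl-1,4-benzoquinone; 3 (E)-penta-1,3-diene
Product: 4 rac-(4aS*,8S*,8aR*)-8a-bromo-2,8-dimethyl-4a,5,8,8a-tetrahydronaphthalene-1,4-dione (H-4a and Br cis, C8 methyl on the face opposite to Br)
Conditions: 3 (3 equiv), toluene, 40 °C, sealed vessel, dark; evaporated below 30 °C, used crude
Reagents that add atoms: none
Why: This is a normal-electron-demand Diels–Alder reaction, concerted but asynchronous, in which the s-cis diene adds suprafacially across C2=C3 of 2 with C4a–C5 forming ahead of C8–C8a; the closest known reaction type is the halogen-steered cycloaddition of 2-bromo-1,4-benzoquinones with 1-substituted butadienes. Ring A closes in this single intermolecular [4+2] event as a cyclohexene (C6=C7) fused to ring B. C4a and C8a come out cis because the dienophile geometry is retained, and C8 follows from the E geometry of the diene combined with the endo transition state (ring B carbonyls under the diene), which puts the C8 methyl anti to bromine. Orientation: the bromine lone pair and the C6 methyl of 2 both push electron density through their double bonds into the C4 carbonyl, so the C1 carbonyl governs the LUMO, its beta carbon C3 carries the larger coefficient and joins the unsubstituted, larger-HOMO terminus of 3, and the methyl-bearing terminus is left to bond to C–Br. Site selectivity: the inductively electron-poor bromoalkene should react faster than the methyl-substituted C5=C6 bond, and Lewis acids are left out because binding at the more basic, unhindered C4 carbonyl would reverse the polarization. All three stereocentres are transient and disappear in step 3.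

Step 3
Reactants: 4 bromo adduct
Product: 7 2,8-dimethylnaphthalene-1,4-dione, via 5,8-dihydroquinone 5 (not isolated), via naphthalene-1,4-diol 6 (not isolated)
Conditions: Et3N (1.5 equiv), CH2Cl2, 0 °C → rt, then stirred under O2 (air)
Reagents that add atoms: none
Why: E1cB loss of HBr across C4a–C8a gives 5, the amine removes its doubly allylic C5/C8 hydrogens so that it tautomerizes to the aromatic diol 6, and base-promoted autoxidation of this menadiol-type hydroquinone gives the quinone (the usual dehydrobromination–aromatization of bromoquinone Diels–Alder adducts).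

Step 4
Reactants: 7 2,8-dimethylnaphthalene-1,4-dione
Product: 8 3-(chloromethyl)-2,8-dimethylnaphthalene-1,4-dione
Conditions: 37% aq. HCHO, HCl (g), 0 °C → rt
Reagents that add atoms: formaldehyde, C=O; hydrogen chloride, Cl
Why: Acid-mediated chloromethylation of a 2-methyl-1,4-naphthoquinone, known for menadione itself, can only strike C3, the one free position of ring B, because ring A is deactivated by both carbonyl groups.

Step 5
Reactants: 9 (2E,6E)-farnesol
Product: 10 (2E,6E)-farnesyl bromide
Conditions: PBr3 (0.4 equiv), Et2O, −10 → 0 °C
Reagents that add atoms: phosphorus tribromide, BrP(Br)Br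
Why: Bromination of a primary allylic alcohol through its phosphite ester (SN2) at low temperature should leave both E olefins and the allylic position unrearranged.

Step 6
Reactants: 10 (2E,6E)-farnesyl bromide
Product: 11 (2E,6E)-farnesyl phenyl sulfone
Conditions: PhSO2Na, DMF, rt
Reagents that add atoms: sodium benzenesulfinate, [Na+].[O-]S(=O)c1ccccc1
Why: S-alkylation of the ambident sulfinate by a soft primary allylic bromide (SN2) in a dipolar aprotic solvent gives the sulfone without allylic transposition.

Step 7
Reactants: 12 geraniol
Product: 13 benzyl geranyl ether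
Conditions: NaH, BnBr, n-Bu4NI (cat.), THF, 0 °C → rt
Reagents that add atoms: benzyl bromide, BrCc1ccccc1
Why: Williamson ether synthesis installs a group that withstands SeO2, PBr3 and the sulfonyl carbanion and can leave together with the sulfone in step 11.

Step 8
Reactants: 13 benzyl geranyl ether
Product: 14 (2E,6E)-8-(benzyloxy)-2,6-dimethylocta-2,6-dien-1-ol
Conditions: SeO2 (0.1 equiv), t-BuOOH (2 equiv), salicylic acid (0.1 equiv), CH2Cl2, 0 °C → rt
Reagents that add atoms: tert-butyl hydroperoxide, CC(C)(C)OO (oxygen relayed through catalytic SeO2, O=[Se]=O)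
Why: The catalytic Riley allylic oxidation (ene reaction, then [2,3]-sigmatropic shift of the allylseleninic acid) attacks the electron-rich isopropylidene unit rather than the oxygen-deactivated allylic-ether olefin and hydroxylates the methyl group trans to the chain, which fixes the future C10'=C11' olefin as E.

Step 9
Reactants: 14 allylic alcohol
Product: 15 (2E,6E)-8-(benzyloxy)-1-bromo-2,6-dimethylocta-2,6-diene
Conditions: PBr3 (0.4 equiv), Et2O, −10 → 0 °C
Reagents that add atoms: phosphorus tribromide, BrP(Br)Br
Why: The same SN2-type phosphite-ester bromination of a primary allylic alcohol applies here, the benzyl ether is inert to it, and neither olefin should move.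

Step 10
Reactants: 11 (2E,6E)-farnesyl phenyl sulfone; 15 allylic bromide
Product: 16 racemic benzyl (2E,6E,10E,14E)-3,7,11,15,19-pentamethyl-9-(phenylsulfonyl)icosa-2,6,10,14,18-pentaenyl ether
Conditions: 11, n-BuLi, THF–DMPU, −78 °C; then 15, −78 → −20 °C
Reagents that add atoms: none
Why: Alkylation of the sulfone-stabilized allyl carbanion at its alpha carbon with a primary allylic bromide (Biellmann-type head-to-tail coupling) forms the future C12'–C13' bond with all olefin geometries kept, and the new sulfone-bearing stereocentre is racemic and is erased in step 11.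

Step 11
Reactants: 16 coupled sulfone
Product: 17 (2E,6E,10E,14E)-geranylfarnesol (3,7,11,15,19-pentamethylicosa-2,6,10,14,18-pentaen-1-ol)
Conditions: Li, EtNH2, THF, −78 °C; then NH4Cl
Reagents that add atoms: none
Why: Dissolving-metal reduction cleaves the allylic C–S bond and the benzylic C–O bond in one operation, a pairing established for all-E polyprenols, while isolated trisubstituted olefins and the allylic alkoxide resist reduction at low temperature.

Step 12
Reactants: 17 geranylfarnesol
Product: 18 (2E,6E,10E,14E)-geranylfarnesyl chloride
Conditions: NCS, Me2S, CH2Cl2, −30 → 0 °C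
Reagents that add atoms: N-chlorosuccinimide, O=C1CCC(=O)N1Cl
Why: In the Corey–Kim chlorination the alkoxysulfonium salt is displaced by chloride in SN2 fashion under nearly neutral conditions, so the primary allylic chloride should form without transposition or E/Z leakage.

Step 13
Reactants: 18 geranylfarnesyl chloride; 19 1-(trimethylsilyl)propyne
Product: 21 (5E,9E,13E,17E)-6,10,14,18,22-pentamethyltricosa-5,9,13,17,21-pentaen-1-yne, via TMS-enyne 20 (not isolated)
Conditions: 19, n-BuLi, THF, −78 → −20 °C; 18, −78 °C → rt; then MeOH, K2CO3 (cat.), rt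
Reagents that add atoms: none
Why: The propargylic lithium reagent from 19 displaces the primary allylic chloride (SN2, forming C4'–C5') while the silyl group blocks the acetylenic terminus and disfavours allene formation, and base-catalysed methanolysis of the C–Si bond then frees the terminal alkyne.

Step 14
Reactants: 21 C28 alkyne; 8 3-(chloromethyl)-2,8-dimethylnaphthalene-1,4-dione
Product: 23 2,8-dimethyl-3-[(2E,6E,10E,14E,18E)-3,7,11,15,19,23-hexamethyltetracosa-2,6,10,14,18,22-hexaenyl]naphthalene-1,4-dione, via alkenylalane 22 (not isolated)
Conditions: Me3Al (2 equiv), Cp2ZrCl2 (0.25 equiv), ClCH2CH2Cl, 0 °C → rt; excess Me3Al and solvent removed in vacuo, residue taken up in hexane and decanted; then 8, NiCl2(PPh3)2 (5 mol %) pre-reduced with n-BuLi (10 mol %), THF, −20 °C → rt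
Reagents that add atoms: trimethylaluminium, C[Al](C)C
Why: Negishi zirconium-catalysed syn-carboalumination puts methyl on the internal and aluminium on the terminal alkyne carbon on the same side, which sets C2'=C3' as E, and the known cross-coupling of alkenylalanes with chloromethylquinones under zerovalent nickel forms C1'–C2' with retention of geometry faster than the alane attacks the quinone carbonyls.

Compound list
1 | 2,4-dibromo-6-methylphenol | Cc1cc(Br)cc(Br)c1O | starting material
2 | 2-bromo-6-methyl-1,4-benzoquinone | O=C1C(Br)=CC(=O)C=C1C | intermediate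
3 | (E)-penta-1,3-diene | C/C=C/C=C | starting material
4 | rac-(4aS*,8S*,8aR*)-8a-bromo-2,8-dimethyl-4a,5,8,8a-tetrahydronaphthalene-1,4-dione (cis-fused endo adduct, relative configuration shown) | O=C1C(C)=CC(=O)[C@@H]2CC=C[C@H](C)[C@]12Br | intermediate
5 | 2,8-dimethyl-5,8-dihydronaphthalene-1,4-dione (racemic, not isolated) | O=C1C(C)=CC(=O)C2=C1C(C)C=CC2 | intermediate
6 | 2,8-dimethylnaphthalene-1,4-diol (not isolated) | Oc1c(C)cc(O)c2cccc(C)c12 | intermediate
7 | 2,8-dimethylnaphthalene-1,4-dione | O=C1C(C)=CC(=O)c2cccc(C)c12 | intermediate
8 | 3-(chloromethyl)-2,8-dimethylnaphthalene-1,4-dione | O=C1C(C)=C(CCl)C(=O)c2cccc(C)c12 | intermediate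
9 | (2E,6E)-farnesol | CC(C)=CCC/C(C)=C/CC/C(C)=C/CO | starting material
10 | (2E,6E)-farnesyl bromide | CC(C)=CCC/C(C)=C/CC/C(C)=C/CBr | intermediate
11 | (2E,6E)-farnesyl phenyl sulfone | CC(C)=CCC/C(C)=C/CC/C(C)=C/CS(=O)(=O)c1ccccc1 | intermediate
12 | geraniol | CC(C)=CCC/C(C)=C/CO | starting material
13 | benzyl geranyl ether | CC(C)=CCC/C(C)=C/COCc1ccccc1 | intermediate
14 | (2E,6E)-8-(benzyloxy)-2,6-dimethylocta-2,6-dien-1-ol | OC/C(C)=C/CC/C(C)=C/COCc1ccccc1 | intermediate
15 | (2E,6E)-8-(benzyloxy)-1-bromo-2,6-dimethylocta-2,6-diene | BrC/C(C)=C/CC/C(C)=C/COCc1ccccc1 | intermediate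
16 | benzyl (2E,6E,10E,14E)-3,7,11,15,19-pentamethyl-9-(phenylsulfonyl)icosa-2,6,10,14,18-pentaenyl ether (racemic at C9) | CC(C)=CCC/C(C)=C/CC/C(C)=C/C(S(=O)(=O)c1ccccc1)C/C(C)=C/CC/C(C)=C/COCc1ccccc1 | intermediate
17 | (2E,6E,10E,14E)-geranylfarnesol | CC(C)=CCC/C(C)=C/CC/C(C)=C/CC/C(C)=C/CC/C(C)=C/CO | intermediate
18 | (2E,6E,10E,14E)-geranylfarnesyl chloride | CC(C)=CCC/C(C)=C/CC/C(C)=C/CC/C(C)=C/CC/C(C)=C/CCl | intermediate
19 | 1-(trimethylsilyl)propyne | CC#C[Si](C)(C)C | starting material
20 | trimethyl[(5E,9E,13E,17E)-6,10,14,18,22-pentamethyltricosa-5,9,13,17,21-pentaen-1-ynyl]silane (not isolated) | CC(C)=CCC/C(C)=C/CC/C(C)=C/CC/C(C)=C/CC/C(C)=C/CCC#C[Si](C)(C)C | intermediate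
21 | (5E,9E,13E,17E)-6,10,14,18,22-pentamethyltricosa-5,9,13,17,21-pentaen-1-yne | CC(C)=CCC/C(C)=C/CC/C(C)=C/CC/C(C)=C/CC/C(C)=C/CCC#C | intermediate
22 | dimethyl[(1E,5E,9E,13E,17E)-2,6,10,14,18,22-hexamethyltricosa-1,5,9,13,17,21-hexaenyl]alane (not isolated) | CC(C)=CCC/C(C)=C/CC/C(C)=C/CC/C(C)=C/CC/C(C)=C/CC/C(C)=C/[Al](C)C | intermediate
23 | 2,8-dimethyl-3-[(2E,6E,10E,14E,18E)-3,7,11,15,19,23-hexamethyltetracosa-2,6,10,14,18,22-hexaenyl]naphthalene-1,4-dione (8-methylmenaquinone-6) | CC(C)=CCC/C(C)=C/CC/C(C)=C/CC/C(C)=C/CC/C(C)=C/CC/C(C)=C/CC1=C(C)C(=O)c2c(C)cccc2C1=O | target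

Total step count: 14.
Longest linear sequence: 8 steps (12 → 13 → 14 → 15 → 16 → 17 → 18 → 21 → 23). The quinone branch takes 4 steps to 8 and the sulfone branch 2 steps to 11.

Steps most likely to fail

Risk 1, step 2. One methyl group polarizes diene 3 only weakly, so orientational control may leak toward the C5-methyl series. The adduct may also shed HBr early and then enter redox exchange with unreacted quinone. The fallback sets out from 2 and returns at 7, forming the same two bonds with a doubly polarized diene. This is (E)-2-(trimethylsilyloxy)penta-1,3-diene F1, made from commercial (E)-pent-3-en-2-one with LiN(i-Pr)2 and then Me3SiCl. Its enol-ether CH2 terminus is far more nucleophilic than that of 3, and its methyl-bearing terminus again ends on C–Br. Cycloaddition with 2 in toluene at room temperature should give rac-8a-bromo-2,8-dimethyl-6-(trimethylsilyloxy)-4a,5,8,8a-tetrahydronaphthalene-1,4-dione F2. Et3N in air followed by dilute HCl should remove HBr, aromatize ring A and cleave the silyl ether to give 6-hydroxy-2,8-dimethylnaphthalene-1,4-dione F3. Tf2O and pyridine convert it into 6,8-dimethyl-5,8-dioxo-5,8-dihydronaphthalen-2-yl trifluoromethanesulfonate F4. Palladium-catalysed formate reduction (Pd(OAc)2, PPh3, HCO2H, Et3N, DMF, 60 °C, air on work-up) removes the surplus oxygen and rejoins the route at 7.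

Risk 2, step 11. Cleavage of the allylic C–S bond by electron transfer passes through an allyl radical and an allyl anion. This allows migration of the C14'=C15' olefin and partial E-to-Z leakage, and the isomers would be hard to remove later. The fallback sets out from 16 and returns at 17, separating the two cleavages and replacing electron transfer at the sulfone by a pi-allylpalladium hydride substitution. PdCl2(dppp) (cat.) with LiEt3BH in THF at 0 °C should deliver hydride to the less substituted allyl terminus with the olefin left in place, giving benzyl (2E,6E,10E,14E)-geranylfarnesyl ether F5. The benzyl group alone is then removed with LiC10H8 (lithium naphthalenide) in THF at −25 °C. That cleavage generates no allyl intermediate in the chain and gives 17.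

Risk 3, step 14. Incomplete carboalumination, methyl transfer from residual Me3Al, and reduction of or addition to the free quinone by the alane or by low-valent nickel may all erode the coupling. The fallback sets out from 7, uses alane 22 made from 21 as before, and returns at 23. It carries the quinone through the coupling as its hydroquinone dimethyl ether and also bypasses step 4. Na2S2O4 reduces 7 to diol 6, which Me2SO4 and KOH convert into 1,4-dimethoxy-2,8-dimethylnaphthalene F6. Paraformaldehyde and HCl in AcOH chloromethylate the only free position of the electron-rich ring to give 3-(chloromethyl)-1,4-dimethoxy-2,8-dimethylnaphthalene F7. Coupling of F7 with 22 under zerovalent nickel from NiCl2(PPh3)2 and n-BuLi gives 3-[(2E,6E,10E,14E,18E)-hexaprenyl]-1,4-dimethoxy-2,8-dimethylnaphthalene F8. Oxidative demethylation with (NH4)2Ce(NO3)6 in MeCN–CH2Cl2–H2O at 0 °C releases 23.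

Further compounds
F1 | step 2 | (E)-2-(trimethylsilyloxy)penta-1,3-diene | C=C(O[Si](C)(C)C)/C=C/C
F2 | step 2 | rac-8a-bromo-2,8-dimethyl-6-(trimethylsilyloxy)-4a,5,8,8a-tetrahydronaphthalene-1,4-dione (relative configuration as in 4) | O=C1C(C)=CC(=O)[C@@H]2CC(O[Si](C)(C)C)=C[C@H](C)[C@]12Br
F3 | step 2 | 6-hydroxy-2,8-dimethylnaphthalene-1,4-dione | O=C1C(C)=CC(=O)c2cc(O)cc(C)c12
F4 | step 2 | 6,8-dimethyl-5,8-dioxo-5,8-dihydronaphthalen-2-yl trifluoromethanesulfonate | O=C1C(C)=CC(=O)c2cc(OS(=O)(=O)C(F)(F)F)cc(C)c12
F5 | step 11 | benzyl (2E,6E,10E,14E)-geranylfarnesyl ether | CC(C)=CCC/C(C)=C/CC/C(C)=C/CC/C(C)=C/CC/C(C)=C/COCc1ccccc1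
F6 | step 14 | 1,4-dimethoxy-2,8-dimethylnaphthalene | COc1c(C)cc(OC)c2cccc(C)c12
F7 | step 14 | 3-(chloromethyl)-1,4-dimethoxy-2,8-dimethylnaphthalene | COc1c(C)c(CCl)c(OC)c2cccc(C)c12
F8 | step 14 | 3-[(2E,6E,10E,14E,18E)-3,7,11,15,19,23-hexamethyltetracosa-2,6,10,14,18,22-hexaenyl]-1,4-dimethoxy-2,8-dimethylnaphthalene | CC(C)=CCC/C(C)=C/CC/C(C)=C/CC/C(C)=C/CC/C(C)=C/CC/C(C)=C/Cc1c(C)c(OC)c2c(C)cccc2c1OC
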